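**Retrosynthetic overview**
1. The target is the 10,12-bis-angelate of a longipinene-type enone diol (17); the last step is a double esterification.
2. The cyclobutane (ring C) is closed last by the C2–C7 bond, as in the himachalyl → longipinyl step of the presumed biosynthesis. A tertiary C7 cation of a cis-fused 6/7 enone is trapped by C2 of its extended silyl dienol ether, which returns the enone directly.
3. The six-membered ring (ring A) comes from a Diels–Alder reaction of a cycloheptenone with 1-acetoxy-3-methylbutadiene; a trans-fused acetonide controls the face.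
4. The seven-membered ring (ring B) comes from ring-closing metathesis at C1=C6 of a diene made by iridium-catalysed tert-(hydroxy)prenylation, which sets C11; C10 is then set by oxidation and hydroxyl-directed reduction.
5. Order of ring formation: ring B, then ring A, then ring C.

**Convention and assumption (one line):** names use biogenetic numbers (cyclobutane C1–C2–C7–C6; ring A = C1–C6 with C5 ketone and C3=C4; ring B = C1, C6–C11; C12 = CH2O on C11; C13, C14, C15 = methyls on C11, C7, C3), and the ligand enantiomer in step 1 is assumed to give the (2R) quaternary centre as the usual anti diol (use the antipodal ligand if the sense is opposite; steps 3–4 make the C10 outcome of step 1 irrelevant).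

---

**Step 1**
Reactants: 1 hex-5-en-1-ol; 2 2-methyl-2-vinyloxirane (racemic)
Product: 3 (2R,3R)-2-ethenyl-2-methyloct-7-ene-1,3-diol
Conditions: (η3-C3H5)Ir[(S)-Tol-BINAP](C,O-4-cyano-3-nitrobenzoate) (5 mol%), K3PO4 (5 mol%), 2 (3 equiv), THF, 60 °C
Reagents that add atoms: none
Why: Iridium-catalysed transfer-hydrogenative tert-(hydroxy)prenylation; the alcohol is dehydrogenated to the aldehyde, the racemic vinyl epoxide gives interconverting π-allyliridium species, and chair-like carbonyl addition under ligand control sets the quaternary C11.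

**Step 2**
Reactants: 3 (2R,3R)-2-ethenyl-2-methyloct-7-ene-1,3-diol
Product: 4 (1R,2R)-2-(hydroxymethyl)-2-methylcyclohept-3-en-1-ol
Conditions: second-generation Grubbs catalyst (5 mol%), CH2Cl2 (5 mM), 40 °C
Reagents that add atoms: none
Why: Ring-closing metathesis of the two terminal alkenes closes ring B at the C1=C6 bond with loss of ethene; no stereocentre is touched.

**Step 3**
Reactants: 4 (1R,2R)-2-(hydroxymethyl)-2-methylcyclohept-3-en-1-ol
Product: 5 (1R)-1-methyl-7-oxocyclohept-2-ene-1-carbaldehyde
Conditions: Dess–Martin periodinane (2.6 equiv), NaHCO3, CH2Cl2, 0 °C → rt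
Reagents that add atoms: none
Why: Dess–Martin oxidation of both alcohols; C11 has no α-hydrogen and cannot epimerise, and the C10 centre is deliberately erased.

**Step 4**
Reactants: 5 (1R)-1-methyl-7-oxocyclohept-2-ene-1-carbaldehyde
Product: 7 (1S,2R)-2-(hydroxymethyl)-2-methylcyclohept-3-en-1-ol, via hydroxy ketone 6 (not isolated)
Conditions: Me4NBH(OAc)3 (6 equiv), MeCN–AcOH (1:1), −30 °C → rt
Reagents that add atoms: none
Why: The aldehyde is reduced first, then a hydroxyl-directed (Evans–Saksena) reduction delivers hydride to the C10 ketone from the face carrying CH2OH, so the new 10-OH is trans to C12 and cis to the C13 methyl.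

**Step 5**
Reactants: 7 (1S,2R)-2-(hydroxymethyl)-2-methylcyclohept-3-en-1-ol
Product: 8 (4aR,9aS)-2,2,4a-trimethyl-4,4a,7,8,9,9a-hexahydrocyclohepta[d][1,3]dioxine
Conditions: 2,2-dimethoxypropane, PPTS (cat.), CH2Cl2, rt
Reagents that add atoms: 2,2-dimethoxypropane, COC(C)(C)OC
Why: Acetal exchange gives the trans-fused 1,3-dioxane, which protects both hydroxyls and locks the C13 methyl axial next to C1.

**Step 6**
Reactants: 8 (4aR,9aS)-2,2,4a-trimethyl-4,4a,7,8,9,9a-hexahydrocyclohepta[d][1,3]dioxine
Product: 9 (4aR,9aS)-2,2,4a-trimethyl-4,4a,9,9a-tetrahydrocyclohepta[d][1,3]dioxin-7(8H)-one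
Conditions: Rh2(cap)4 (dirhodium tetracaprolactamate, 1 mol%), t-BuOOH (70% aq., 6 equiv), K2CO3, CH2Cl2, rt
Reagents that add atoms: tert-butyl hydroperoxide, CC(C)(C)OO
Why: Dirhodium-catalysed allylic C–H oxidation; C7 is the only allylic position bearing hydrogens (C11 is quaternary), so the C7 enone forms regioselectively.

**Step 7**
Reactants: 10 3-methylbut-2-enal
Product: 11 (E)-3-methylbuta-1,3-dien-1-yl acetate
Conditions: isopropenyl acetate, TsOH (cat.), reflux with removal of acetone
Reagents that add atoms: isopropenyl acetate, CC(=C)OC(C)=O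
Why: Acid-catalysed enol acetylation of the enal through its extended enol gives the (E)-1-acetoxy diene.

**Step 8**
Reactants: 9 (4aR,9aS)-2,2,4a-trimethyl-4,4a,9,9a-tetrahydrocyclohepta[d][1,3]dioxin-7(8H)-one; 11 (E)-3-methylbuta-1,3-dien-1-yl acetate
Product: 12 cis-6/7-fused keto acetate (acetonide; C7 ketone; C3=C4; 5-OAc cis to C7)
Conditions: EtAlCl2 (0.5 equiv), 11 (3 equiv), toluene, −40 → 0 °C
Reagents that add atoms: none
Why: Lewis-acid-catalysed endo Diels–Alder reaction; the acetoxy terminus bonds to C6 and the methyl ends up on C3 ("ortho/para" rules), the cis-alkene gives the cis ring fusion, and the diene adds to the face of C1=C6 opposite the axial C13 methyl, which sets C1 and C6 relative to C11.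

**Step 9**
Reactants: 12 cis-6/7-fused keto acetate
Product: 13 cis-6/7-fused diol (acetonide; C7 tertiary carbinol with C14 methyl; C5 allylic alcohol)
Conditions: MeLi (5 equiv), CeCl3 (2 equiv), THF, −78 → 0 °C; aq. NH4Cl
Reagents that add atoms: methyllithium, [Li]C
Why: Organocerium 1,2-addition to the hindered, enolisable C7 ketone, with the excess MeLi cleaving the acetate; the C7 configuration is irrelevant because C7 becomes a cation.

**Step 10**
Reactants: 13 cis-6/7-fused diol
Product: 14 cis-6/7-fused hydroxy enone (acetonide; C5 ketone; C3=C4; C7-OH)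
Conditions: MnO2 (20 equiv), CH2Cl2, rt
Reagents that add atoms: none
Why: Chemoselective MnO2 oxidation of the allylic secondary alcohol; the tertiary alcohol and the C6 stereocentre are untouched under neutral conditions.

**Step 11**
Reactants: 14 cis-6/7-fused hydroxy enone
Product: 17 (1R,2R,5S,6R,7S,8R)-5-hydroxy-6-(hydroxymethyl)-2,6,9-trimethyltricyclo[5.4.0.0(2,8)]undec-9-en-11-one, via bis-silyl dienol ether 15 (not isolated), via tricyclic acetonide 16 (not isolated)
Conditions: TMSOTf (2.5 equiv), i-Pr2NEt (3 equiv), CH2Cl2, −78 → 0 °C; TiCl4 (3.5 equiv), −78 → −40 °C; then 1 M HCl, THF, rt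
Reagents that add atoms: none
Why: Proposed new method: soft enolisation at the accessible γ-CH2 (C6–H is hindered) gives the linear dienol ether and silylates the C7 carbinol; TiCl4 ionises the tertiary silyl ether and C2 attacks the C7 cation through a boat-like transition state, an intramolecular vinylogous Mukaiyama-type SN1 alkylation whose closest precedents are the Lewis-acid tert-alkylation of silyl enol ethers and the biosynthetic terpinyl → pinyl closure. Loss of silicon gives a non-nucleophilic enone so the closure does not reverse, attack through the C15 methylene would give an anti-Bredt enone, the cis ring fusion fixes the configurations at C2 and C7, and acidic work-up removes the acetonide.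

**Step 12**
Reactants: 17 tricyclic diol; 18 (Z)-2-methylbut-2-enoic acid (angelic acid)
Product: 20 CNP0240716.1 (target), via mixed anhydride 19 (not isolated)
Conditions: 18 (4 equiv), 2,4,6-trichlorobenzoyl chloride (4 equiv), Et3N (4.4 equiv), toluene, rt; then 17, toluene, 80 °C
Reagents that add atoms: none
Why: Yamaguchi-type mixed-anhydride esterification without a nucleophilic catalyst acylates both hydroxyls while avoiding Z → E isomerisation to the tiglate; no stereocentre is touched.

---

**Compound list**
1 | hex-5-en-1-ol | C=CCCCCO | starting material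
2 | 2-methyl-2-vinyloxirane (isoprene monoxide, racemic) | CC1(CO1)C=C | starting material
3 | (2R,3R)-2-ethenyl-2-methyloct-7-ene-1,3-diol | OC[C@@](C)(C=C)[C@H](O)CCCC=C | intermediate
4 | (1R,2R)-2-(hydroxymethyl)-2-methylcyclohept-3-en-1-ol | OC[C@@]1(C)C=CCCC[C@H]1O | intermediate
5 | (1R)-1-methyl-7-oxocyclohept-2-ene-1-carbaldehyde | O=C[C@@]1(C)C=CCCCC1=O | intermediate
6 | (2R)-2-(hydroxymethyl)-2-methylcyclohept-3-en-1-one | OC[C@@]1(C)C=CCCCC1=O | intermediate (not isolated)
7 | (1S,2R)-2-(hydroxymethyl)-2-methylcyclohept-3-en-1-ol | OC[C@@]1(C)C=CCCC[C@@H]1O | intermediate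
8 | (4aR,9aS)-2,2,4a-trimethyl-4,4a,7,8,9,9a-hexahydrocyclohepta[d][1,3]dioxine | CC1(C)OC[C@@]2(C)C=CCCC[C@@H]2O1 | intermediate
9 | (4aR,9aS)-2,2,4a-trimethyl-4,4a,9,9a-tetrahydrocyclohepta[d][1,3]dioxin-7(8H)-one | CC1(C)OC[C@@]2(C)C=CC(=O)CC[C@@H]2O1 | intermediate
10 | 3-methylbut-2-enal | CC(C)=CC=O | starting material
11 | (E)-3-methylbuta-1,3-dien-1-yl acetate | CC(=C)/C=C/OC(C)=O | intermediate
12 | cis-6/7-fused keto acetate: 10,12-acetonide, C7 ketone, C3=C4, 5-OAc cis to C7, H-1 and H-6 on the face of O-10 and C13 | CC1(C)OC[C@@]2(C)[C@H]3CC(C)=C[C@@H](OC(C)=O)[C@H]3C(=O)CC[C@@H]2O1 | intermediate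
13 | cis-6/7-fused diol: as 12 with C5-OH and C7(OH)CH3 (C7 epimers) | CC1(C)OC[C@@]2(C)[C@H]3CC(C)=C[C@@H](O)[C@H]3C(C)(O)CC[C@@H]2O1 | intermediate
14 | cis-6/7-fused hydroxy enone: C5 ketone, C3=C4, C7(OH)CH3 | CC1(C)OC[C@@]2(C)[C@H]3CC(C)=CC(=O)[C@H]3C(C)(O)CC[C@@H]2O1 | intermediate
15 | bis-silyl dienol ether: C5(OTMS)=C4–C3(CH3)=C2, C7(OTMS)CH3 | CC1(C)OC[C@@]2(C)[C@H]3C=C(C)C=C(O[Si](C)(C)C)[C@H]3C(C)(O[Si](C)(C)C)CC[C@@H]2O1 | intermediate (not isolated)
16 | tricyclic acetonide (10,12-acetonide of 17) | CC1(C)OC[C@@]2(C)[C@@H]3[C@H]4C(=O)C=C(C)[C@@H]3[C@@]4(C)CC[C@@H]2O1 | intermediate (not isolated)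
17 | (1R,2R,5S,6R,7S,8R)-5-hydroxy-6-(hydroxymethyl)-2,6,9-trimethyltricyclo[5.4.0.0(2,8)]undec-9-en-11-one | OC[C@@]1(C)[C@@H]2[C@H]3C(=O)C=C(C)[C@@H]2[C@@]3(C)CC[C@@H]1O | intermediate
18 | (Z)-2-methylbut-2-enoic acid (angelic acid) | C/C=C(/C)C(=O)O | starting material
19 | (Z)-2-methylbut-2-enoic 2,4,6-trichlorobenzoic anhydride | C/C=C(/C)C(=O)OC(=O)c1c(Cl)cc(Cl)cc1Cl | intermediate (not isolated)
20 | [(1R,2R,5S,6R,7S,8R)-2,6,9-trimethyl-5-[(Z)-2-methylbut-2-enoyl]oxy-11-oxotricyclo[5.4.0.0(2,8)]undec-9-en-6-yl]methyl (Z)-2-methylbut-2-enoate; biogenetic descriptors 1S,2R,6R,7R,10S,11R | C/C=C(/C)C(=O)OC[C@@]1(C)[C@@H]2[C@H]3C(=O)C=C(C)[C@@H]2[C@@]3(C)CC[C@@H]1OC(=O)/C(C)=C\C | target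

---

**Step count:** 12 steps in total; longest linear sequence 11 steps (steps 1–6 and 8–12, from hex-5-en-1-ol).

**The three steps most likely to fail, each with a fallback**

Step 11 (cationic cyclobutane closure). The likely failures are loss of a proton or a 1,2-hydride shift from the C7 cation to give himachaladienones, formation of the cross-conjugated enol ether, and attack through C4. The fallback sets out from 14 and returns at 16. Compound 14 is heated with isopropenyl acetate and TsOH; as with steroidal enones, this acid-catalysed, thermodynamic enol acetylation gives only the linear dienol acetate and also acetylates the tertiary alcohol, with no base that could trigger β-elimination, giving the dienol acetate/tertiary acetate F1. SnCl4 in CH2Cl2 at −78 °C then ionises the tertiary acetate and the enol acetate terminates the cyclisation to 16, which is hydrolysed to 17 as in step 11.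

Step 8 (Diels–Alder on a hindered, γ,γ-disubstituted cycloheptenone with an acid-sensitive diene). The fallback sets out from 9 and returns at 14. Compound 9 is combined with 2-methylbuta-1,3-diene under a mixed aluminium Lewis acid (AlBr3/AlMe3, toluene, 0 °C), the diene class with the best precedent for such enones, to give the cis-fused ketone F2, which lacks the C5 oxygen. MeLi/CeCl3 gives the tertiary alcohol F3, and allylic oxidation of the ring-A alkene at C5 with CrO3/3,5-dimethylpyrazole (−20 °C) gives 14; the C5 oxygen is thus introduced late instead of being carried in the diene.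

Step 12 (double angeloylation of a neopentyl primary and a hindered secondary alcohol without isomerisation). The fallback sets out from 17 and returns at 20. Both hydroxyls of 17 are esterified with 2-[bis(2,2,2-trifluoroethoxy)phosphoryl]propanoic acid (DCC, DMAP, CH2Cl2), an unhindered acid that cannot isomerise, to give the bis(phosphonopropionate) F4. A double Still–Gennari olefination with acetaldehyde (KHMDS, 18-crown-6, THF, −78 °C) then builds both (Z)-2-methylbut-2-enoates on the molecule, giving 20.

**Further compounds**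
F1 | step 11 | dienol acetate/tertiary acetate of 14: C5(OAc)=C4–C3(CH3)=C2, C7(OAc)CH3 | CC1(C)OC[C@@]2(C)[C@H]3C=C(C)C=C(OC(C)=O)[C@H]3C(C)(OC(C)=O)CC[C@@H]2O1
F2 | step 8 | cis-6/7-fused ketone from 2-methylbuta-1,3-diene: C7 ketone, C3=C4, C5H2 | CC1(C)OC[C@@]2(C)[C@H]3CC(C)=CC[C@H]3C(=O)CC[C@@H]2O1
F3 | step 8 | tertiary alcohol of F2: C7(OH)CH3 (C7 epimers) | CC1(C)OC[C@@]2(C)[C@H]3CC(C)=CC[C@H]3C(C)(O)CC[C@@H]2O1
F4 | step 12 | 10,12-bis{2-[bis(2,2,2-trifluoroethoxy)phosphoryl]propanoate} of 17 | CC(P(=O)(OCC(F)(F)F)OCC(F)(F)F)C(=O)OC[C@@]1(C)[C@@H]2[C@H]3C(=O)C=C(C)[C@@H]2[C@@]3(C)CC[C@@H]1OC(=O)C(C)P(=O)(OCC(F)(F)F)OCC(F)(F)F
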